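## The problem

The target is an unbranched furanoterpenoid chain (C6 to C18, ending in a 3-substituted furan) joined through an exocyclic C5=C6 alkene to a 3-methyltetronic acid (O1, C2 to C5) whose C4 oxygen carries a palmitoyl group. No rings are fused, so the work is chain construction, one heterocycle and one acylation. The only stereocentre is C7 (S). Nothing in the molecule can relay chirality to it and it controls nothing else, so it must be set by a reagent or catalyst and then merely kept intact. The C5=C6 alkene is E, which puts the chain cis to the C4 acyloxy group. This is expected to be the more congested isomer of a 5-ylidene tetronate, so equilibrating methods such as aldol condensation and dehydration would favour the wrong geometry; the geometry has to be transferred stereospecifically. The two trisubstituted E alkenes (C11=C12, C15=C16) are best bought with farnesol. The furan does not tolerate strong acid, electrophilic halogen or oxidants, and the trisubstituted alkenes do not tolerate strong acid. The 4-O-acyl tetronate is a vinylogous mixed anhydride that passes its acyl group to nucleophiles, so it is made last. The enabling feature is that C7 is β to C5 through C6: with C5 as a thioester carbonyl and C6=C7 as its alkene, C7 becomes the β-carbon of an achiral Michael acceptor and its methyl group becomes the nucleophile. The adduct then holds C5 and C6 at the oxidation levels from which a C5≡C6 alkyne, and from it a stereodefined C5=C6 alkene, can be drawn.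

## Retrosynthesis

**Target 32 to tetronic acid 30 and palmitoyl chloride 31.** The enol ester O–C(O) bond is cut first. Tetronic acid 30 is robust by comparison, and the methyl group at C3 blocks C-acylation, so the forward reaction only has to be a mild O-acylation that leaves the E alkene alone.

**Tetronic acid 30 to (E)-α-iodoenone 28 and CO2.** The O1–C5 and C2–C3 bonds are cut. Cutting C5=C6 instead (aldol and dehydration) or adding a carboxylate anti across a C5≡C6 alkyne would both deliver the Z isomer. A vinyl iodide at C5 with the chain already cis to C4 lets a copper-mediated C–O coupling close the lactone with retention. The precursor 28 is an open-chain ethyl ketone, which is carboxylated at C3 (through carboxylate 29) before ring closure. The forward reaction must couple faster than the β-keto carboxylate loses CO2 and must not scramble the alkene.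

**Iodoenone 28 to ynone 26, then to alkyne 23 and amide 24.** The C5–I and C6–H bonds come from a syn hydrostannation of ynone 26 (through stannane 27) followed by iodinolysis with retention. The C4–C5 bond comes from acylation of the lithium acetylide 25 with N-methoxy-N-methylpropanamide 24, which brings C2-free C3, its methyl group and C4 in one piece. The forward steps must place tin at the α-carbon and add syn.

**Alkyne 23 to aldehyde 21 to thioester 20.** No carbon–carbon bond is cut. C5 and C6 of the alkyne are the carbonyl and α-carbons of 20, so reduction to aldehyde 21 and elimination through alkenyl nonaflate 22 give 23 with the carbon count unchanged. A homologating alkyne synthesis would need a C6 aldehyde with C7 α to the carbonyl and open to epimerisation; here C7 is always β or further.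

**Thioester 20 to enethioate 18 and MeMgBr.** The C7–CH3 bond is cut. This is the only disconnection that creates the stereocentre from a wholly achiral chain, with a catalytic chiral source, while leaving C5 and C6 functionalised. The forward reaction needs 1,4- over 1,2-addition and facial control from the ligand alone (through magnesium enolate 19).

**Enethioate 18 to aldehyde 12 and ylide 17.** The C6=C7 bond is cut as a Wittig reaction of a stabilised ylide, which gives the E geometry the key step requires. Ylide 17 comes from bromothioacetate 15 (through salt 16), itself from ethanethiol 13 and bromoacetyl bromide 14.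

**Aldehyde 12 to aldehyde 10 to epoxide 9.** The C7–C8 bond is cut as a one-carbon homologation through enol ether 11. Aldehyde 10 arises from 9 by oxidative excision of acetone, so the epoxide serves as a latent aldehyde that survives organometallic chemistry.

**Epoxide 9 to allylic chloride 5 and 3-(chloromethyl)furan 7.** The C17–C18 bond is cut as a copper-catalysed coupling of Grignard reagent 8 with 5. The terminal oxidation is placed before the furan arrives because N-bromosuccinimide would attack the furan. Chloride 5 comes from farnesol 1 through acetate 2, bromohydrin 3 and epoxy alcohol 4; chloride 7 comes from furan-3-ylmethanol 6.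

## Roads not taken

**Alternative 1: sulfone linchpin with a chiral-pool epoxide.** The cut is at C8–C9 and C9–C10, with C7 bought as (R)-2-methyloxirane A2. In the forward step lithiated methyl phenyl sulfone A3 opens A2 at its CH2, and after a second deprotonation the sulfonyl carbanion is alkylated by the allylic bromide A4 to give the hydroxy sulfone A1.
- Merits: the stereocentre is purchased enantiopure, which no catalytic step can beat, and three pieces are joined in one flask.
- Weak points: in A1 the future C7 carries a hydroxyl group where the target needs C6. The C6–C7 bond would have to be formed at an unactivated secondary carbon with clean inversion, where an sp or sp2 carbon nucleophile competes with elimination. The sulfone must also be removed reductively beside a furan, and A4 needs its own allylic oxidation.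
- Comparison: this road is better in enantiopurity and convergence. The chosen plan sets against it that C7 is formed with C5 and C6 already attached at useful oxidation levels, so no substitution at the stereocentre is ever needed.

**Alternative 2: lithiation–borylation.** The cut is at C7–C8. Sparteine-complexed lithiated ethyl 2,4,6-tri(propan-2-yl)benzoate A7 adds to the primary boronic ester A6, and 1,2-migration of C8 from boron to carbon gives the secondary boronic ester A5.
- Merits: reagent control of this kind usually gives very high enantiomer ratios. A6 could be reached from aldehyde 10 in about three steps, and a stereospecific alkynylation of the boronic ester (Zweifel-type olefination and elimination) would lead to alkyne 23 in about the same number of steps as here, without the aldehyde-to-alkyne conversion.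
- Weak points: it needs stoichiometric sparteine and s-BuLi at −78 °C in a molecule with acidic furan α-hydrogens. The later alkynylation uses electrophilic halogen near the furan and the alkenes. As formulated, A5 is (2R): because the priority ranking changes when boron is replaced by carbon, a retentive C–C bond formation from A5 would give (R) at C7, so the antipodal carbenoid or an invertive coupling would be required.
- Comparison: this road is equal in length and probably better in selectivity. The chosen plan offers a chiral source used at a few mol%, both ligand enantiomers on the shelf, simpler reagents and a product at the thioester oxidation level.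

**Alternative 3: ene-reductase on the intact furanopolyene.** The cut is the C7–H and C8–H bonds. An Old Yellow Enzyme reduces only the aldehyde-conjugated alkene of enal A9, and a coupled alcohol dehydrogenase traps the product as alcohol A8.
- Merits: this is clearly the shortest road. A9 would come from the farnesyl-type furan A10 by allylic oxidation of the terminal E-methyl group. Oxidation of A8 to aldehyde A11 and Seyferth–Gilbert homologation would reach alkyne 23 in about six linear steps against eleven here, with no protecting groups and no epoxide detour.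
- Weak points: the allylic oxidation must choose one of several allylic positions in a polyene that also carries a furan. Acceptance of a lipophilic C20 enal by an ene-reductase of the required facial preference would need screening. C7 is α to an aldehyde in A11 and must survive the basic alkynylation.
- Comparison: this road is better in step count. The chosen plan sets against it a predictable, substrate-general catalyst and a stereocentre that is never α to a carbonyl group.

Key step: step 12

Assumption on ligand sense: the (R,S_Fe) enantiomer of Josiphos is taken to give the (3R) adduct from linear β-alkyl (E)-enethioates, so the (S,R_Fe) enantiomer, (S)-1-[(R_p)-2-(diphenylphosphino)ferrocenyl]ethyldicyclohexylphosphine, is specified for 20. If the first run shows the opposite sense, only the ligand enantiomer is exchanged.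

Remark: compounds 3, 4, 5 and 9 are racemic at the oxygen-bearing carbon, which leaves as acetone in step 7.

## Route

Step 1
Reactants: 1 (2E,6E)-farnesol
Product: 2 (2E,6E)-farnesyl acetate
Conditions: Ac2O, pyridine, DMAP (cat.), CH2Cl2, 0 °C to rt
Reagents that add atoms: acetic anhydride, CC(=O)OC(C)=O
Why: Standard O-acetylation of a primary allylic alcohol; the acetate lowers the electron density of the 2,3-alkene ahead of the electrophilic bromination.

Step 2
Reactants: 2 (2E,6E)-farnesyl acetate
Product: 3 (2E,6E)-10-bromo-11-hydroxy-3,7,11-trimethyldodeca-2,6-dien-1-yl acetate (racemic)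
Conditions: NBS, THF/H2O (2:1), 0 °C
Reagents that add atoms: N-bromosuccinimide, O=C1CCC(=O)N1Br; water, O
Why: Bromohydrin formation in aqueous THF is selective for the terminal trisubstituted alkene of farnesyl esters; water opens the bromonium ion at the tertiary carbon.

Step 3
Reactants: 3 (2E,6E)-10-bromo-11-hydroxy-3,7,11-trimethyldodeca-2,6-dien-1-yl acetate (racemic)
Product: 4 (2E,6E)-9-(3,3-dimethyloxiran-2-yl)-3,7-dimethylnona-2,6-dien-1-ol (racemic)
Conditions: K2CO3, MeOH, rt
Reagents that add atoms: none
Why: Intramolecular Williamson etherification closes the epoxide, and the same carbonate/methanol medium transesterifies the acetate to free the allylic alcohol.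

Step 4
Reactants: 4 (2E,6E)-9-(3,3-dimethyloxiran-2-yl)-3,7-dimethylnona-2,6-dien-1-ol (racemic)
Product: 5 3-[(3E,7E)-9-chloro-3,7-dimethylnona-3,7-dien-1-yl]-2,2-dimethyloxirane (racemic)
Conditions: MsCl, LiCl, 2,4,6-collidine, DMF, 0 °C
Reagents that add atoms: lithium chloride, [Li+].[Cl-]
Why: Sulfonate activation and chloride displacement under buffered conditions convert primary allylic alcohols to chlorides without allylic transposition or loss of alkene geometry; the trisubstituted epoxide is not touched at 0 °C.

Step 5
Reactants: 6 furan-3-ylmethanol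
Product: 7 3-(chloromethyl)furan
Conditions: SOCl2, pyridine, Et2O, 0 °C
Reagents that add atoms: thionyl chloride, ClS(Cl)=O
Why: Deoxychlorination of a primary heteroarylmethanol with pyridine as acid scavenger; the volatile chloride is used at once.

Step 6
Reactants: 7 3-(chloromethyl)furan; 5 3-[(3E,7E)-9-chloro-3,7-dimethylnona-3,7-dien-1-yl]-2,2-dimethyloxirane (racemic)
Product: 9 3-[(3E,7E)-10-(3,3-dimethyloxiran-2-yl)-4,8-dimethyldeca-3,7-dien-1-yl]furan (racemic), via 3-furylmethylmagnesium chloride 8 (not isolated)
Conditions: Mg, THF, 0 °C to rt; then 5, Li2CuCl4 (3 mol%), THF, 0 °C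
Reagents that add atoms: none
Why: Copper-catalysed cross-coupling of a 3-furylmethyl Grignard reagent with a primary allylic chloride is a known head-to-head (SN2) alkylation that keeps the E geometry and has been applied to prenyl-type chlorides bearing a remote trisubstituted epoxide.

Step 7
Reactants: 9 3-[(3E,7E)-10-(3,3-dimethyloxiran-2-yl)-4,8-dimethyldeca-3,7-dien-1-yl]furan (racemic)
Product: 10 (4E,8E)-11-(furan-3-yl)-4,8-dimethylundeca-4,8-dienal
Conditions: H5IO6, THF/Et2O, 0 °C
Reagents that add atoms: none
Why: Periodic acid opens the epoxide and cleaves the resulting glycol in one operation (Malaprade-type cleavage), releasing acetone; short exposure at 0 °C should spare the furan and the alkenes.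

Step 8
Reactants: 10 (4E,8E)-11-(furan-3-yl)-4,8-dimethylundeca-4,8-dienal
Product: 12 (5E,9E)-12-(furan-3-yl)-5,9-dimethyldodeca-5,9-dienal, via enol ether 11 (not isolated)
Conditions: Ph3P(CH2OMe)Cl, KN(SiMe3)2, THF, 0 °C; 10, −78 °C to rt; then 2 M aq HCl, rt
Reagents that add atoms: (methoxymethyl)triphenylphosphonium chloride, COC[P+](c1ccccc1)(c1ccccc1)c1ccccc1.[Cl-]; water, O
Why: Wittig methoxymethylenation and hydrolysis of the enol ether is the standard one-carbon aldehyde homologation; dilute acid at room temperature is mild enough for a 3-alkylfuran and trisubstituted alkenes.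

Step 9
Reactants: 13 ethanethiol; 14 bromoacetyl bromide
Product: 15 S-ethyl 2-bromoethanethioate
Conditions: pyridine, CH2Cl2, 0 °C
Reagents that add atoms: none
Why: Thioesterification; the acyl bromide reacts with the thiol far faster than the α-bromide does.

Step 10
Reactants: 15 S-ethyl 2-bromoethanethioate
Product: 17 S-ethyl 2-(triphenyl-λ5-phosphanylidene)ethanethioate, via phosphonium bromide 16 (not isolated)
Conditions: PPh3, CH2Cl2, rt; then 10% aq Na2CO3
Reagents that add atoms: triphenylphosphine, c1ccc(cc1)P(c1ccccc1)c1ccccc1
Why: SN2 quaternisation of the phosphine followed by deprotonation of the acidic phosphonium salt gives the stabilised ylide.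

Step 11
Reactants: 12 (5E,9E)-12-(furan-3-yl)-5,9-dimethyldodeca-5,9-dienal; 17 S-ethyl 2-(triphenyl-λ5-phosphanylidene)ethanethioate
Product: 18 S-ethyl (2E,7E,11E)-14-(furan-3-yl)-7,11-dimethyltetradeca-2,7,11-trienethioate
Conditions: CH2Cl2, reflux
Reagents that add atoms: none
Why: Wittig reaction of a stabilised ylide with an unhindered aliphatic aldehyde gives the (E)-enethioate with high selectivity.

Step 12
Reactants: 18 S-ethyl (2E,7E,11E)-14-(furan-3-yl)-7,11-dimethyltetradeca-2,7,11-trienethioate
Product: 20 S-ethyl (3S,7E,11E)-14-(furan-3-yl)-3,7,11-trimethyltetradeca-7,11-dienethioate, via magnesium enolate 19 (not isolated)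
Conditions: MeMgBr (1.2 equiv), CuBr·SMe2 (2 mol%), (S,R_Fe)-Josiphos (2.4 mol%), t-BuOMe, −75 °C, slow addition of 18; MeOH, then aq NH4Cl
Reagents that add atoms: methylmagnesium bromide, C[Mg]Br
Why: MeMgBr converts the CuBr–diphosphine complex into a chiral methylcopper species of monovalent copper, which binds the s-cis enethioate as a π-complex with magnesium on the carbonyl oxygen. Oxidative addition at the β-carbon C7 gives a trivalent copper intermediate, and reductive elimination forms the C7–CH3 bond and releases magnesium enolate 19, which is protonated on quench. The closest known reaction type is the copper/Josiphos-catalysed enantioselective conjugate addition of MeMgBr to β-alkyl α,β-unsaturated S-alkyl thioesters. No ring is closed. The C7 stereocentre is set by the ligand enantiomer alone, since the substrate has no other stereogenic element. The step needs 1,4- rather than 1,2-addition, which the thioester and the low temperature secure, and facial selectivity, which depends on the geometrically pure E alkene from step 11 and on slow addition to suppress the uncatalysed background. The isolated trisubstituted alkenes and the furan are not Michael acceptors and should not compete for copper.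

Step 13
Reactants: 20 S-ethyl (3S,7E,11E)-14-(furan-3-yl)-3,7,11-trimethyltetradeca-7,11-dienethioate
Product: 21 (3S,7E,11E)-14-(furan-3-yl)-3,7,11-trimethyltetradeca-7,11-dienal
Conditions: iBu2AlH, CH2Cl2, −78 °C; aq potassium sodium tartrate
Reagents that add atoms: none
Why: Partial hydride reduction of an S-alkyl thioester stops at the aldehyde at −78 °C; C7 is β to the carbonyl group and cannot epimerise.

Step 14
Reactants: 21 (3S,7E,11E)-14-(furan-3-yl)-3,7,11-trimethyltetradeca-7,11-dienal
Product: 23 3-[(3E,7E,12S)-4,8,12-trimethyltetradeca-3,7-dien-13-yn-1-yl]furan, via alkenyl nonaflate 22 (not isolated)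
Conditions: nonafluorobutane-1-sulfonyl fluoride, P2-Et phosphazene base (EtN=P(NMe2)2–N=P(NMe2)3, 2.3 equiv), DMF, −30 °C to rt
Reagents that add atoms: none
Why: One-pot O-sulfonylation of the aldehyde enolate and base-induced elimination of the alkenyl nonaflate gives the terminal alkyne without change of carbon count, a known aldehyde-to-alkyne conversion; the C7–H bond is not acidic enough for the phosphazene base, so the stereocentre should persist.

Step 15
Reactants: 23 3-[(3E,7E,12S)-4,8,12-trimethyltetradeca-3,7-dien-13-yn-1-yl]furan; 24 N-methoxy-N-methylpropanamide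
Product: 26 (6S,10E,14E)-17-(furan-3-yl)-6,10,14-trimethylheptadeca-10,14-dien-4-yn-3-one, via lithium acetylide 25 (not isolated)
Conditions: n-BuLi (1.0 equiv), THF, −78 °C; then 24, −78 to 0 °C; aq NH4Cl
Reagents that add atoms: none
Why: Weinreb ketone synthesis: the lithium acetylide adds once to the N-methoxy-N-methylamide and the ynone is released only on work-up; one equivalent of n-BuLi at −78 °C removes only the alkyne hydrogen.

Step 16
Reactants: 26 (6S,10E,14E)-17-(furan-3-yl)-6,10,14-trimethylheptadeca-10,14-dien-4-yn-3-one
Product: 28 (4E,6S,10E,14E)-17-(furan-3-yl)-4-iodo-6,10,14-trimethylheptadeca-4,10,14-trien-3-one, via α-stannyl enone 27 (not isolated)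
Conditions: Bu3SnH, Pd(PPh3)4 (2 mol%), THF, 0 °C; then I2, CH2Cl2, 0 °C, dark
Reagents that add atoms: iodine, II
Why: Hydrostannation of conjugated ynones with a zerovalent palladium catalyst is a syn addition that places tin on the α-carbon (C5) and hydrogen on C6; iododestannylation proceeds with retention, so iodine ends trans to C7 and the chain cis to the carbonyl group (4E).

Step 17
Reactants: 28 (4E,6S,10E,14E)-17-(furan-3-yl)-4-iodo-6,10,14-trimethylheptadeca-4,10,14-trien-3-one
Product: 30 (5E)-5-[(2S,6E,10E)-13-(furan-3-yl)-2,6,10-trimethyltrideca-6,10-dien-1-ylidene]-4-hydroxy-3-methylfuran-2(5H)-one, via lithium β-keto carboxylate 29 (not isolated)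
Conditions: LiN(SiMe3)2 (1.05 equiv), THF, −78 °C; CO2 (1 atm), −78 to 0 °C; then CuI (20 mol%), 1,10-phenanthroline (40 mol%), Cs2CO3, DMF, CO2 atmosphere, 40 °C, dark; cold aq citric acid
Reagents that add atoms: carbon dioxide, O=C=O
Why: Proposed new method: kinetic deprotonation of the ethyl ketone at C3 and C-carboxylation of the lithium enolate with CO2 give β-keto carboxylate 29, whose monovalent copper carboxylate adds oxidatively into the neighbouring C5–I bond and forms the O1–C5 bond by reductive elimination with retention, closing the five-membered enol lactone with the alkene exocyclic, after which tautomerisation to the tetronate anion removes the product from the decarboxylation equilibrium; the closest known reaction types are the CuI-catalysed intramolecular O-vinylation of carboxylic acids by vinyl halides to five-membered enol lactones with retention of geometry, the carboxylation of ketone lithium enolates with CO2, and the silver-catalysed incorporation of CO2 into conjugated ynones that gives (Z)-ylidene tetronic acids, whereas their combination on a β-keto carboxylate is untested.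

Step 18
Reactants: 30 (5E)-5-[(2S,6E,10E)-13-(furan-3-yl)-2,6,10-trimethyltrideca-6,10-dien-1-ylidene]-4-hydroxy-3-methylfuran-2(5H)-one; 31 hexadecanoyl chloride
Product: 32 (2E)-2-[(2S,6E,10E)-13-(furan-3-yl)-2,6,10-trimethyltrideca-6,10-dien-1-ylidene]-4-methyl-5-oxo-2,5-dihydrofuran-3-yl hexadecanoate
Conditions: Et3N, CH2Cl2, 0 °C (30 used crude)
Reagents that add atoms: none
Why: O-acylation of a tetronic acid with an acid chloride and a tertiary amine; the methyl group at C3 blocks C-acylation, and the mild, non-nucleophilic conditions should leave the E alkene and the product enol ester intact.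

## Compound list

1 | (2E,6E)-farnesol, (2E,6E)-3,7,11-trimethyldodeca-2,6,10-trien-1-ol | CC(C)=CCC/C(C)=C/CC/C(C)=C/CO | starting material
2 | (2E,6E)-farnesyl acetate | CC(C)=CCC/C(C)=C/CC/C(C)=C/COC(C)=O | intermediate
3 | (2E,6E)-10-bromo-11-hydroxy-3,7,11-trimethyldodeca-2,6-dien-1-yl acetate (racemic) | CC(C)(O)C(Br)CC/C(C)=C/CC/C(C)=C/COC(C)=O | intermediate
4 | (2E,6E)-9-(3,3-dimethyloxiran-2-yl)-3,7-dimethylnona-2,6-dien-1-ol (racemic) | CC1(C)OC1CC/C(C)=C/CC/C(C)=C/CO | intermediate
5 | 3-[(3E,7E)-9-chloro-3,7-dimethylnona-3,7-dien-1-yl]-2,2-dimethyloxirane (racemic) | CC1(C)OC1CC/C(C)=C/CC/C(C)=C/CCl | intermediate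
6 | furan-3-ylmethanol | OCc1ccoc1 | starting material
7 | 3-(chloromethyl)furan | ClCc1ccoc1 | intermediate
8 | (furan-3-ylmethyl)magnesium chloride | Cl[Mg]Cc1ccoc1 | intermediate (not isolated)
9 | 3-[(3E,7E)-10-(3,3-dimethyloxiran-2-yl)-4,8-dimethyldeca-3,7-dien-1-yl]furan (racemic) | CC1(C)OC1CC/C(C)=C/CC/C(C)=C/CCc1ccoc1 | intermediate
10 | (4E,8E)-11-(furan-3-yl)-4,8-dimethylundeca-4,8-dienal | O=CCC/C(C)=C/CC/C(C)=C/CCc1ccoc1 | intermediate
11 | 3-[(3E,7E)-12-methoxy-4,8-dimethyldodeca-3,7,11-trien-1-yl]furan (E/Z mixture at the enol ether) | COC=CCC/C(C)=C/CC/C(C)=C/CCc1ccoc1 | intermediate (not isolated)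
12 | (5E,9E)-12-(furan-3-yl)-5,9-dimethyldodeca-5,9-dienal | O=CCCC/C(C)=C/CC/C(C)=C/CCc1ccoc1 | intermediate
13 | ethanethiol | CCS | starting material
14 | bromoacetyl bromide | BrCC(Br)=O | starting material
15 | S-ethyl 2-bromoethanethioate | CCSC(=O)CBr | intermediate
16 | [2-(ethylsulfanyl)-2-oxoethyl]triphenylphosphonium bromide | CCSC(=O)C[P+](c1ccccc1)(c1ccccc1)c1ccccc1.[Br-] | intermediate (not isolated)
17 | S-ethyl 2-(triphenyl-λ5-phosphanylidene)ethanethioate | CCSC(=O)C=P(c1ccccc1)(c1ccccc1)c1ccccc1 | intermediate
18 | S-ethyl (2E,7E,11E)-14-(furan-3-yl)-7,11-dimethyltetradeca-2,7,11-trienethioate | CCSC(=O)/C=C/CCC/C(C)=C/CC/C(C)=C/CCc1ccoc1 | intermediate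
19 | bromomagnesium enolate of 20, bromo{[(3S,7E,11E)-1-(ethylsulfanyl)-14-(furan-3-yl)-3,7,11-trimethyltetradeca-1,7,11-trien-1-yl]oxy}magnesium | CCSC(O[Mg]Br)=C[C@@H](C)CCC/C(C)=C/CC/C(C)=C/CCc1ccoc1 | intermediate (not isolated)
20 | S-ethyl (3S,7E,11E)-14-(furan-3-yl)-3,7,11-trimethyltetradeca-7,11-dienethioate | CCSC(=O)C[C@@H](C)CCC/C(C)=C/CC/C(C)=C/CCc1ccoc1 | intermediate
21 | (3S,7E,11E)-14-(furan-3-yl)-3,7,11-trimethyltetradeca-7,11-dienal | O=CC[C@@H](C)CCC/C(C)=C/CC/C(C)=C/CCc1ccoc1 | intermediate
22 | (3S,7E,11E)-14-(furan-3-yl)-3,7,11-trimethyltetradeca-1,7,11-trien-1-yl nonafluorobutane-1-sulfonate (E/Z mixture at C1) | FC(F)(F)C(F)(F)C(F)(F)C(F)(F)S(=O)(=O)OC=C[C@@H](C)CCC/C(C)=C/CC/C(C)=C/CCc1ccoc1 | intermediate (not isolated)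
23 | 3-[(3E,7E,12S)-4,8,12-trimethyltetradeca-3,7-dien-13-yn-1-yl]furan | C#C[C@@H](C)CCC/C(C)=C/CC/C(C)=C/CCc1ccoc1 | intermediate
24 | N-methoxy-N-methylpropanamide | CCC(=O)N(C)OC | starting material
25 | lithium acetylide of 23, [(3S,7E,11E)-14-(furan-3-yl)-3,7,11-trimethyltetradeca-7,11-dien-1-yn-1-yl]lithium | [Li]C#C[C@@H](C)CCC/C(C)=C/CC/C(C)=C/CCc1ccoc1 | intermediate (not isolated)
26 | (6S,10E,14E)-17-(furan-3-yl)-6,10,14-trimethylheptadeca-10,14-dien-4-yn-3-one | CCC(=O)C#C[C@@H](C)CCC/C(C)=C/CC/C(C)=C/CCc1ccoc1 | intermediate
27 | (4E,6S,10E,14E)-17-(furan-3-yl)-6,10,14-trimethyl-4-(tributylstannyl)heptadeca-4,10,14-trien-3-one | CCC(=O)/C(=C\[C@@H](C)CCC/C(C)=C/CC/C(C)=C/CCc1ccoc1)[Sn](CCCC)(CCCC)CCCC | intermediate (not isolated)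
28 | (4E,6S,10E,14E)-17-(furan-3-yl)-4-iodo-6,10,14-trimethylheptadeca-4,10,14-trien-3-one | CCC(=O)/C(I)=C\[C@@H](C)CCC/C(C)=C/CC/C(C)=C/CCc1ccoc1 | intermediate
29 | lithium (4E,6S,10E,14E)-17-(furan-3-yl)-4-iodo-2,6,10,14-tetramethyl-3-oxoheptadeca-4,10,14-trienoate (both C2 epimers) | [Li+].[O-]C(=O)C(C)C(=O)/C(I)=C\[C@@H](C)CCC/C(C)=C/CC/C(C)=C/CCc1ccoc1 | intermediate (not isolated)
30 | (5E)-5-[(2S,6E,10E)-13-(furan-3-yl)-2,6,10-trimethyltrideca-6,10-dien-1-ylidene]-4-hydroxy-3-methylfuran-2(5H)-one | OC1=C(C)C(=O)O/C1=C/[C@@H](C)CCC/C(C)=C/CC/C(C)=C/CCc1ccoc1 | intermediate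
31 | hexadecanoyl chloride (palmitoyl chloride) | CCCCCCCCCCCCCCCC(Cl)=O | starting material
32 | (2E)-2-[(2S,6E,10E)-13-(furan-3-yl)-2,6,10-trimethyltrideca-6,10-dien-1-ylidene]-4-methyl-5-oxo-2,5-dihydrofuran-3-yl hexadecanoate | CCCCCCCCCCCCCCCC(=O)OC1=C(C)C(=O)O/C1=C/[C@@H](C)CCC/C(C)=C/CC/C(C)=C/CCc1ccoc1 | target

## Step count and least certain steps

Total: 18 steps. Longest linear sequence: 15 steps (steps 1 to 4, 6 to 8 and 11 to 18, from farnesol 1). Steps 5, 9 and 10 are side branches.

**Step 17 (carries the label).** The β-keto carboxylate 29 may lose CO2 on warming before the C–O coupling occurs. The iodoalkene may also lose its geometry through reversible conjugate addition of iodide or carboxylate, or lose iodine by protodehalogenation. The cause is that decarboxylation and the copper coupling run at similar temperatures and the (E)-iodoenone is the less stable isomer. The fallback uses known chemistry and a different ring-closing logic, setting out from ynone 26. Silver-catalysed carboxylative cyclisation (AgOCOPh, MTBD, CO2, MeCN), a documented reaction of conjugated ynones that runs by enolate carboxylation and anti addition across the alkyne, would give the (5Z)-tetronic acid F1. Acylation with 31 as in step 18 would give the (2Z)-palmitate F2. Direct irradiation of degassed F2 near 300 nm would set up a Z/E photostationary mixture, from which 32 is separated and F2 recycled. The route is rejoined at 32. This path is not stereospecific and is held in reserve.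

**Step 12 (key step).** Facial discrimination may be insufficient if uncatalysed or ligand-free copper addition competes, and 1,2-addition to the thioester may occur if the temperature rises. The cause is that control rests on a single catalyst–substrate interaction with no substrate bias. The fallback sets out from aldehyde 12 and replaces catalyst control by auxiliary control of the same C7–CH3 bond formation. A Horner–Wadsworth–Emmons reaction (LiCl, iPr2NEt, MeCN) with the oxazolidinone phosphonate F3 would give the (E)-N-enoyl oxazolidinone F4. MeMgBr with CuBr·SMe2 in THF at −40 °C should add methyl to C7 anti to the phenyl group of the magnesium-chelated s-cis imide, giving the (3S) adduct F5, whose minor diastereomer can be removed by chromatography or crystallisation. LiSEt in THF at 0 °C would cleave the auxiliary and return thioester 20.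

**Step 14.** The (E)-alkenyl nonaflate requires a syn elimination and may not go to completion, the aldehyde may undergo self-aldol condensation before O-sulfonylation, and the base may isomerise the alkyne toward an allene, which would erase C7. The cause is the strong base acting on an enolisable aldehyde. The fallback sets out from aldehyde 21. Condensation with hydrazine hydrate in EtOH would give the hydrazone F6. Barton vinyl iodide synthesis (I2, tetramethylguanidine, THF) would give the 1-iodoalkene F7. Dehydroiodination with LiN(iPr)2 in THF at −78 °C would return alkyne 23.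

**Step 16.** The α-stannyl enone 27 may isomerise through a 1,3-shift of tin to oxygen, the derived (E)-iodoenone may isomerise to the Z form under light or iodide, and part of the tin may be delivered to the β-carbon. The cause is the lability of α-metallated enones. The fallback sets out from alkyne 23 and moves the hydrostannation to the alcohol oxidation level. Acetylide 25 would be added to propanal to give the propargylic alcohol F8. Hydrostannation catalysed by Mo(CO)3(CNtBu)3 (Bu3SnH, THF, 55 °C), which is α-selective and syn for propargylic alcohols, would give the stannyl allylic alcohol F9. Iodine would give the (E)-iodo allylic alcohol F10, and Dess–Martin oxidation buffered with NaHCO3 would return iodoenone 28.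

**Step 6.** Attack at the γ-carbon of the allylic chloride would give a branched isomer, the Grignard reagent may homocouple during its formation, and magnesium halide may open or rearrange the epoxide. The cause is the ambident allylic electrophile and the Lewis-acidic medium. The fallback sets out from chloride 7 and replaces the Grignard reagent by a sulfone-stabilised carbanion. PhSO2Na in DMF would give the furylmethyl sulfone F11. Its lithio derivative (n-BuLi, THF, −78 °C) would be alkylated by chloride 5 to give the sulfone F12. Sodium amalgam with Na2HPO4 in MeOH at −20 °C would remove the sulfonyl group and return epoxide 9.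

## Further compounds

F1 | step 17 | (5Z)-5-[(2S,6E,10E)-13-(furan-3-yl)-2,6,10-trimethyltrideca-6,10-dien-1-ylidene]-4-hydroxy-3-methylfuran-2(5H)-one | OC1=C(C)C(=O)O/C1=C\[C@@H](C)CCC/C(C)=C/CC/C(C)=C/CCc1ccoc1
F2 | step 17 | (2Z)-2-[(2S,6E,10E)-13-(furan-3-yl)-2,6,10-trimethyltrideca-6,10-dien-1-ylidene]-4-methyl-5-oxo-2,5-dihydrofuran-3-yl hexadecanoate | CCCCCCCCCCCCCCCC(=O)OC1=C(C)C(=O)O/C1=C\[C@@H](C)CCC/C(C)=C/CC/C(C)=C/CCc1ccoc1
F3 | step 12 | diethyl {2-oxo-2-[(4R)-2-oxo-4-phenyl-1,3-oxazolidin-3-yl]ethyl}phosphonate | O=C1OC[C@@H](c2ccccc2)N1C(=O)CP(=O)(OCC)OCC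
F4 | step 12 | (4R)-3-[(2E,7E,11E)-14-(furan-3-yl)-7,11-dimethyltetradeca-2,7,11-trienoyl]-4-phenyl-1,3-oxazolidin-2-one | O=C1OC[C@@H](c2ccccc2)N1C(=O)/C=C/CCC/C(C)=C/CC/C(C)=C/CCc1ccoc1
F5 | step 12 | (4R)-3-[(3S,7E,11E)-14-(furan-3-yl)-3,7,11-trimethyltetradeca-7,11-dienoyl]-4-phenyl-1,3-oxazolidin-2-one | O=C1OC[C@@H](c2ccccc2)N1C(=O)C[C@@H](C)CCC/C(C)=C/CC/C(C)=C/CCc1ccoc1
F6 | step 14 | (3S,7E,11E)-14-(furan-3-yl)-3,7,11-trimethyltetradeca-7,11-dienal hydrazone | NN=CC[C@@H](C)CCC/C(C)=C/CC/C(C)=C/CCc1ccoc1
F7 | step 14 | 3-[(3E,7E,12S,13E)-14-iodo-4,8,12-trimethyltetradeca-3,7,13-trien-1-yl]furan | I/C=C/[C@@H](C)CCC/C(C)=C/CC/C(C)=C/CCc1ccoc1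
F8 | step 16 | (6S,10E,14E)-17-(furan-3-yl)-6,10,14-trimethylheptadeca-10,14-dien-4-yn-3-ol (both C3 epimers) | CCC(O)C#C[C@@H](C)CCC/C(C)=C/CC/C(C)=C/CCc1ccoc1
F9 | step 16 | (4E,6S,10E,14E)-17-(furan-3-yl)-6,10,14-trimethyl-4-(tributylstannyl)heptadeca-4,10,14-trien-3-ol (both C3 epimers) | CCC(O)/C(=C\[C@@H](C)CCC/C(C)=C/CC/C(C)=C/CCc1ccoc1)[Sn](CCCC)(CCCC)CCCC
F10 | step 16 | (4E,6S,10E,14E)-17-(furan-3-yl)-4-iodo-6,10,14-trimethylheptadeca-4,10,14-trien-3-ol (both C3 epimers) | CCC(O)/C(I)=C\[C@@H](C)CCC/C(C)=C/CC/C(C)=C/CCc1ccoc1
F11 | step 6 | 3-[(phenylsulfonyl)methyl]furan | O=S(=O)(Cc1ccoc1)c1ccccc1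
F12 | step 6 | 3-[(3E,7E)-10-(3,3-dimethyloxiran-2-yl)-4,8-dimethyl-1-(phenylsulfonyl)deca-3,7-dien-1-yl]furan (racemic at the epoxide, both epimers at the sulfonyl carbon) | CC1(C)OC1CC/C(C)=C/CC/C(C)=C/CC(c1ccoc1)S(=O)(=O)c1ccccc1
A1 | alternative 1 | (2R,6E,10E)-13-(furan-3-yl)-6,10-dimethyl-4-(phenylsulfonyl)trideca-6,10-dien-2-ol (both epimers at the sulfonyl carbon) | O[C@H](C)CC(S(=O)(=O)c1ccccc1)C/C(C)=C/CC/C(C)=C/CCc1ccoc1
A2 | alternative 1 | (R)-2-methyloxirane | C[C@@H]1CO1
A3 | alternative 1 | methyl phenyl sulfone | CS(=O)(=O)c1ccccc1
A4 | alternative 1 | 3-[(3E,7E)-9-bromo-4,8-dimethylnona-3,7-dien-1-yl]furan | BrC/C(C)=C/CC/C(C)=C/CCc1ccoc1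
A5 | alternative 2 | 2-[(2R,6E,10E)-13-(furan-3-yl)-6,10-dimethyltrideca-6,10-dien-2-yl]-4,4,5,5-tetramethyl-1,3,2-dioxaborolane | CC1(C)OB(OC1(C)C)[C@H](C)CCC/C(C)=C/CC/C(C)=C/CCc1ccoc1
A6 | alternative 2 | 2-[(4E,8E)-11-(furan-3-yl)-4,8-dimethylundeca-4,8-dien-1-yl]-4,4,5,5-tetramethyl-1,3,2-dioxaborolane | CC1(C)OB(OC1(C)C)CCC/C(C)=C/CC/C(C)=C/CCc1ccoc1
A7 | alternative 2 | ethyl 2,4,6-tri(propan-2-yl)benzoate | CCOC(=O)c1c(C(C)C)cc(C(C)C)cc1C(C)C
A8 | alternative 3 | (2S,6E,10E)-13-(furan-3-yl)-2,6,10-trimethyltrideca-6,10-dien-1-ol | OC[C@@H](C)CCC/C(C)=C/CC/C(C)=C/CCc1ccoc1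
A9 | alternative 3 | (2E,6E,10E)-13-(furan-3-yl)-2,6,10-trimethyltrideca-2,6,10-trienal | O=C/C(C)=C/CC/C(C)=C/CC/C(C)=C/CCc1ccoc1
A10 | alternative 3 | 3-[(3E,7E)-4,8,12-trimethyltrideca-3,7,11-trien-1-yl]furan | CC(C)=CCC/C(C)=C/CC/C(C)=C/CCc1ccoc1
A11 | alternative 3 | (2S,6E,10E)-13-(furan-3-yl)-2,6,10-trimethyltrideca-6,10-dienal | O=C[C@@H](C)CCC/C(C)=C/CC/C(C)=C/CCc1ccoc1
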